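Follow one molecule.

| flask | substrate | partner | remark | time |
|---|---|---|---|---|
| Saturday's | 0.050 M | 0.25 M (in portions, 4) | run made earlier; portions every 4.0 min |  |
| Wednesday's | 0.075 M | 0.25 M (in portions, 4) | run made earlier; portions every 4.0 min |  |
| Tuesday's | 0.10 M | 0.50 M (in portions, 4) | run made earlier; portions every 4.0 min |  |
| flask | 0.10 M | 0.250 M (in portions, 4) | the portions of partner follow each other after 4.0 min, the first at the start | 15 h |

- Saturday's (time / h: substrate / %, target / %): 1.00: 12.4, 35.8; 3.00: 0, 7.1; 5.00: 0.2, 4.2; 8.00: 0, 4.3; 10.0: 0, 5.2; 15.0: 0.1, 4.4; 20.0: 0, 4.1
- Wednesday's (time / h: substrate / %, target / %): 1.00: 12.6, 35.9; 3.00: 0, 6.8; 5.00: 0, 4.2; 8.00: 0, 3.9; 10.0: 0.4, 4.4; 15.0: 0.1, 5.0; 20.0: 0, 3.9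
- Tuesday's (time / h: substrate / %, target / %): 1.33: 6.8, 25.3; 2.50: 1.2, 8.3; 5.00: 0, 4.5; 10.0: 0, 4.8; 20.0: 0.9, 4.4

(scatter of a reading: 0.5 percentage points)

- the reaction counts as stopped when no species that holds the substrate changes by six tenths of a point or more over the second half of the time
- a reading of substrate is of its free form alone
- a reading of target is of its free form alone

- why nothing more happens at 15 h, or that something still does (all of the substrate has reacted / it is still moving / forward and back rates have come level)
- how much of the substrate has reacted by 15 h
- how much target there is at 15 h, in percent of the substrate charged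

Start with what looks contradictory. In Saturday's run target falls from 35.8% at 1.00 h to 7.1% at 3.00 h, yet it still reads 4.1% at 20.0 h. Carry that early pace on: a plain decay gives 1.41% at 5.00 h, but the reading there is 4.2%. So drop the plain decay and read a fork with a way back: a molecule leaves target and can return.

Now ask for its chances. Average the target readings from 5.00 h on, run by run: 4.44%, 4.28% and 4.57%. These lie within 0.5 percentage points of each other, so take their mean, 4.43%. Call it the sitting share, the chance that a reacted molecule stands as target once the readings lie flat.

This flask has 2.50 equivalents of partner, fewer than any run so far. Assume one partner per substrate, which makes substrate the limiting reagent. Saturday's reading of 12.4% at 1.00 h, read as first-order loss, gives a substrate rate constant of 2.09 h⁻¹, so a half-life of 0.332 h, far shorter than 15 h. So I expect conversion of >99.9% in this flask, a stop with all of the substrate reacted, and target at the sitting share.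

The forecast says forward and back rates have come level, with conversion 100% (98% to 100%) and target 4.4% (3.8% to 5%), reading the plateau thus: “this looks like a concentration-independent equilibrium between target and its unimolecular follow-on product”. I differ from it on the ending.

    substrate ⇌ open intermediate (K = 4.18, k = 0.0362 min⁻¹)
    partner → second intermediate (k = 0.0335 min⁻¹)
    open intermediate + second intermediate → target (k = 3.49 M⁻¹ min⁻¹)
    target ⇌ isomer of the product (K = 22.3, k = 0.0285 min⁻¹)

In the flask all of the substrate has reacted, with conversion 100% and target 4.29%. Beside that target, the isomer of the product holds 95.7% at 15.0 h. Multiply the sitting share by the conversion: 4.43%, against the flask's 4.29%. Now take the neighbour charged with 0.15 M of partner, 1.50 equivalents. The sitting share again says 4.43%, and that neighbour holds 4.29% of target at 15.0 h.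

The earlier runs and the new flask are calculated for an exercise; scatter was added.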